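(The earlier runs and the new flask stem from a simulated flask with constants of no real substance; noise was put on by code.)

In amounts, Monday's run ended near 2.40 mM of target from its 10 mM charge and Saturday's run near 4.00 mM from 40 mM, so the target grew less than the charge. Starting material takes up dissolved gas to give target, and it is also lost to side product A and, with target, to side product B. The gas crosses from the gas phase.

| setting | Monday's | Saturday's | flask |
|---|---|---|---|
| starting material | 10 mM | 40 mM | 20 mM |
| gas phase | 9.3 mM (held) | 9.3 mM (held) | 9.3 mM (held) |
| remark | run made earlier | run made earlier |  |
| time |  |  | 3.0 min |

- Monday's (time / min: target / %): 0.200: 1; 0.333: 5; 0.667: 17; 1.33: 22; 2.50: 24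
- Saturday's (time / min: target / %): 0.200: 2; 0.333: 1; 0.667: 9; 1.33: 11; 2.50: 10

(standard deviation of a reading: 1.5 percentage points)

- percentages count the starting material that a species holds: one side product B counts as two
- at the start none of the gas is dissolved
- the numbers in the tables scatter with a standard deviation of 1.5 percentage points
- steps under discussion: gas phase <-> dissolved gas; starting material + dissolved gas -> target; starting material -> side product A; dissolved gas -> decomposition product; starting material + target -> side product B

- the target standing at 3.0 min, as a percentage of the starting material charged
- the change that raises the amount of target at 3.0 min, in percent of the starting material charged most ("none" if none brings more than 2 percentage points) (grey / violet / none)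
- amount of target at 3.0 min, in percent of the starting material charged, after grey

- grey: doubling the transfer coefficient of the gas phase, all else as stated
- violet: doubling the saturation concentration of gas phase, all else as stated

Two chemists argue over this flask. The first holds a supply view: target follows the gas that has crossed, so grey, the faster crossing, should pay like violet. The second holds a plateau view. Monday's run reads 17 % at 0.667 min against a last reading of 24 %, which gives 0.541 min as the approach time, the time in which the gap between target and its plateau shrinks by the factor e. That reading is shorter than the 3.0 min asked, and the gap left then is 0.391 % of the plateau, so she argues that gas crossing late buys little.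

My own reckoning puts the plateau at 20 mM, the geometric mean of the two charges, at the geometric mean of the last readings, 15.5 %, a little below the forecast. On that plateau the supply view expects about 31.0 % after grey.

The forecast takes the plateau side: 16.5 % (range 14 % to 19 %), best change violet, and 24 % after grey (range 20 % to 29 %), holding that “Doubling the saturation concentration exactly doubles dissolved gas at all times”.

The flask gives 18.4 %. Violet adds 11 percentage points, grey adds 1.6 points and reaches 20.0 %, so the best change is violet and the plateau view wins.

    gas phase ⇌ dissolved gas, rate k1*(csat - [dissolved gas]) (kL = 0.0820 s⁻¹)
    starting material + dissolved gas → target (k = 1.30 M⁻¹ s⁻¹)
    starting material → side product A (k = 0.0140 s⁻¹)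
    dissolved gas → decomposition product (k = 2.00 × 10⁻⁵ s⁻¹)
    starting material + target → side product B (k = 2.00 M⁻¹ s⁻¹)

The largest single effect on this flask's target is the step from starting material and target to side product B: without it the flask gives 37.2 % instead of 18.4 % . The drag of the crossing is a smaller part of the shortfall: with it removed this flask gives 21.8 %. The supply view's region is the start of this flask, with dissolved gas at 6.27 mM after 0.300 min, below the saturation concentration of 9.3 mM. The forecast's number would fail if this flask were read early: by 0.744 min the answer has moved 5 points. At 1.50 min the approach time gives 17.3 %, and this flask holds 17.3 %.

Read at 50 s, the same flask should stand at 14.5 % by the approach time; the computed target is 14.2 %.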